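The synthesis (labdane numbering) rests on cutting ring A out of the cis-decalin. C1–C10 and C4–C5 are formed in one catalytic asymmetric Diels–Alder reaction between 2,6-dimethyl-1,4-benzoquinone (future ring B, C5–C10, with C17 and C20) and the siloxydiene from mesityl oxide (C1–C4 with the C4 gem-dimethyl). The step exploits the cis C5–C10 fusion of rings A and B, with H-5 and the C10 methyl on one face. It delivers both stereocentres, the C2 oxygen (as silyl enol ether) and the C6/C9 carbonyls at once. Afterwards C17 is oxidised by γ-enolisation and 1,3-transposition, C2 and C6 are reduced, and the butenolide is attached by B-alkyl Suzuki coupling.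

Key step: step 2

Numbering: ring A = C1–C5, C10; ring B = C5–C10; C17 on C8; C18/C19 on C4; C20 on C10; C11–C12 linker; C13–C16 butenolide; β is the face of C20; the target is (2S,5R,6S,10S).

Assumption: the (R)-prolinol-derived oxazaborolidinium is taken to expose the quinone face that leads to the (5R,10S) adduct, following the usual α-C–H···O binding picture for quinones; if the opposite sense were found, the (S)-catalyst would be used with nothing else changed.

Step 1
Reactants: 1 mesityl oxide (4-methylpent-3-en-2-one)
Product: 3 4-methyl-2-(tert-butyldimethylsilyloxy)penta-1,3-diene, via lithium dienolate 2 (not isolated)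
Conditions: LiN(iPr)2, THF, −78 °C; then TBSCl, DMPU, −78 °C → rt
Reagents that add atoms: tert-butyldimethylsilyl chloride, CC(C)(C)[Si](C)(C)Cl
Why: Kinetic deprotonation of the acetyl CH3 (α′) gives the cross-conjugated enolate, which is trapped on oxygen (kinetic silyl enol ether formation), so the CH2=C(OSi)–CH=CMe2 diene is obtained without a stereocentre.

Step 2
Reactants: 3 4-methyl-2-(tert-butyldimethylsilyloxy)penta-1,3-diene; 4 2,6-dimethyl-1,4-benzoquinone
Product: 5 cis-adduct (4aR,8aS)-7-(tert-butyldimethylsilyloxy)-2,5,5,8a-tetramethyl-4a,5,8,8a-tetrahydronaphthalene-1,4-dione (labdane: C2 TBS enol ether, C6 and C9 ketones, C7=C8, 5β-H, 10β-CH3)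
Conditions: (R)-3,3-diphenyl-1-(o-tolyl)tetrahydro-1H,3H-pyrrolo[1,2-c][1,3,2]oxazaborole·Tf2NH (20 mol %), CH2Cl2, −78 → −20 °C; Et3N quench
Reagents that add atoms: none
Why: The N-protonated oxazaborolidine binds the C6 carbonyl, the only quinone carbonyl flanked by vinylic C–H (which supplies the α-C–H···O contact), and thereby makes methyl-bearing C10 the electrophilic β-carbon of the C5=C10 bond. The nucleophilic CH2 terminus of the siloxydiene (C1) bonds to C10 and the dimethylated terminus (C4) to C5 in a strongly asynchronous, suprafacial [4+2] cycloaddition; the closest known reaction type is the oxazaborolidinium-catalysed Diels–Alder reaction of 2-silyloxydienes with methyl-substituted benzoquinones. Ring A is closed as a six-membered carbocycle by intermolecular [4+2] annulation, both ring bonds being made in the same operation. C10 (S) and C5 (R) arise together: suprafacial addition holds H-5 and the C10 methyl cis, and the aryl group of the catalyst, which covers one face of the bound dienophile, decides that both are β. The step needs regio- and enantioface selectivity: the former follows from pairing the nucleophilic diene terminus with the activated β-carbon (which also avoids two adjacent quaternary carbons), the latter from the catalyst, and no site selectivity is required because the two quinone C=C bonds are related by symmetry. The demanding element is the (Z)-methyl of the diene terminus, which disfavours the s-cis conformer, so a higher temperature and catalyst loading than usual are planned.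

Step 3
Reactants: 5 cis-adduct
Product: 6 (5R,10S) C9 ketone carrying C2 (Δ2) and C6 (Δ6) TBS enol ethers and the 8(17)-exo-methylene group
Conditions: TBSOTf, Et3N, CH2Cl2, −78 → 0 °C; used directly
Reagents that add atoms: tert-butyldimethylsilyl trifluoromethanesulfonate, CC(C)(C)[Si](C)(C)OS(=O)(=O)C(F)(F)F
Why: Soft γ-enolisation (vinylogous silyl enol ether formation): O-silylation of the C6 carbonyl and loss of a C17 methyl proton give the extended dienol ether, because the C9 carbonyl has no enolisable position and the α′ C5–H is a hindered tertiary hydrogen, so the C5 configuration should be untouched.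

Step 4
Reactants: 6 bis(silyl enol ether) exo-methylene ketone
Product: 7 9-ethynyl-9-hydroxy derivative of 6 (tertiary propargylic, allylic alcohol; C9 configuration left open)
Conditions: HC≡CMgBr, CeCl3, THF, −78 → 0 °C; pH 7 aqueous quench
Reagents that add atoms: ethynylmagnesium bromide, C#C[Mg]Br
Why: 1,2-Addition of a small alkynyl organometallic to a hindered, non-enolisable ketone (acetylides do not add 1,4 to the exo-methylene enone); the new C9 centre is inconsequential because it becomes sp2 in step 5.

Step 5
Reactants: 7 C9 ethynyl carbinol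
Product: 9 17-trimethylsilyloxy-9-ethynyl-Δ8 compound with C2 and C6 TBS enol ethers, via primary allylic alcohol 8 (not isolated)
Conditions: Ph3SiOReO3 (5 mol %), BSA, Et2O, −50 → 0 °C
Reagents that add atoms: N,O-bis(trimethylsilyl)acetamide, CC(=N[Si](C)(C)C)O[Si](C)(C)C
Why: Perrhenate-ester [3,3]-sigmatropic 1,3-transposition of a tertiary allylic alcohol moves the oxygen from C9 to C17 and the double bond into C8=C9 (tetrasubstituted, conjugated with the alkyne and the C6 enol ether); the alkyne offers no second allyl system, and BSA silylates only the primary alcohol, which pulls the equilibrium and keeps the medium non-acidic for the enol ethers.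

Step 6
Reactants: 9 TMS ether
Product: 10 (5R,10S)-9-ethynyl-17-hydroxy-Δ8-2,6-dione
Conditions: Bu4NF, AcOH, THF, −78 → 0 °C
Reagents that add atoms: none
Why: Fluoride cleaves the silyl ether and both silyl enol ethers, and the ring-B dienolate should be protonated kinetically at C7 (α), giving the β,γ-unsaturated C6 ketone with C8=C9 still conjugated to the alkyne; the acetic acid buffer guards C5 and C7 against base.

Step 7
Reactants: 10 diketo alcohol
Product: 11 (2S,5R,6S,10S)-9-ethynyl-Δ8-2,6,17-triol
Conditions: NaBH4, CeCl3·7H2O, MeOH/THF, −78 → −20 °C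
Reagents that add atoms: none
Why: Luche-type 1,2-reduction in which hydride should reach both carbonyls from the convex β-face of the folded cis-decalin: at C2 the axial C10–C9 bond and the axial 4α-methyl block the α-face of ring A in the conformer with C9 axial (equatorial attack, 2α-OH, 2S), and at C6 the axial C4 with its methyls screens the α-face of ring B (6α-OH, 6S).

Step 8
Reactants: 11 triol enyne
Product: 12 (2S,5R,6S,10S)-9-vinyl-Δ8-2,6,17-triol
Conditions: H2 (1 atm), Pd/CaCO3 poisoned with Pb(OAc)2, quinoline, EtOAc, rt
Reagents that add atoms: none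
Why: Lindlar-type semi-hydrogenation of the terminal alkyne of a conjugated enyne stops at the diene and leaves the tetrasubstituted C8=C9 bond alone.

Step 9
Reactants: 12 triol diene; 13 4-bromofuran-2(5H)-one
Product: 15 target (2S,5R,6S,10S)-triol butenolide, via alkylborane 14 (not isolated)
Conditions: 9-BBN dimer (excess), THF, 0 °C → rt; then 13, PdCl2(dppf), AsPh3, aq K3PO4, DMF, rt
Reagents that add atoms: none
Why: Anti-Markovnikov hydroboration of the only unhindered alkene places boron on C12, and B-alkyl Suzuki–Miyaura coupling with the β-bromobutenolide forms C12–C13; the three hydroxyls are carried as borinates that are released on work-up.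

Compound list
1 | mesityl oxide | CC(=O)C=C(C)C | starting material
2 | lithium 4-methylpenta-1,3-dien-2-olate | [Li+].[O-]C(=C)C=C(C)C | intermediate
3 | 4-methyl-2-(tert-butyldimethylsilyloxy)penta-1,3-diene | C=C(O[Si](C)(C)C(C)(C)C)C=C(C)C | intermediate
4 | 2,6-dimethyl-1,4-benzoquinone | CC1=CC(=O)C=C(C)C1=O | starting material
5 | (4aR,8aS)-7-(tert-butyldimethylsilyloxy)-2,5,5,8a-tetramethyl-4a,5,8,8a-tetrahydronaphthalene-1,4-dione | CC1(C)C=C(O[Si](C)(C)C(C)(C)C)C[C@]2(C)C(=O)C(C)=CC(=O)[C@H]12 | intermediate
6 | (5R,10S) C9 ketone with C2 and C6 TBS enol ethers and 8(17)-methylene | CC1(C)C=C(O[Si](C)(C)C(C)(C)C)C[C@]2(C)C(=O)C(=C)C=C(O[Si](C)(C)C(C)(C)C)[C@H]12 | intermediate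
7 | 9-ethynyl-9-hydroxy derivative of 6 (C9 unassigned) | CC1(C)C=C(O[Si](C)(C)C(C)(C)C)C[C@]2(C)C(O)(C#C)C(=C)C=C(O[Si](C)(C)C(C)(C)C)[C@H]12 | intermediate
8 | 9-ethynyl-17-hydroxy-Δ8 compound with C2 and C6 TBS enol ethers | CC1(C)C=C(O[Si](C)(C)C(C)(C)C)C[C@]2(C)C(C#C)=C(CO)C=C(O[Si](C)(C)C(C)(C)C)[C@H]12 | intermediate
9 | 17-O-trimethylsilyl ether of 8 | CC1(C)C=C(O[Si](C)(C)C(C)(C)C)C[C@]2(C)C(C#C)=C(CO[Si](C)(C)C)C=C(O[Si](C)(C)C(C)(C)C)[C@H]12 | intermediate
10 | (5R,10S)-9-ethynyl-17-hydroxy-Δ8-2,6-dione | CC1(C)CC(=O)C[C@]2(C)C(C#C)=C(CO)CC(=O)[C@H]12 | intermediate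
11 | (2S,5R,6S,10S)-9-ethynyl-Δ8-2,6,17-triol | CC1(C)C[C@H](O)C[C@]2(C)C(C#C)=C(CO)C[C@H](O)[C@H]12 | intermediate
12 | (2S,5R,6S,10S)-9-vinyl-Δ8-2,6,17-triol | CC1(C)C[C@H](O)C[C@]2(C)C(C=C)=C(CO)C[C@H](O)[C@H]12 | intermediate
13 | 4-bromofuran-2(5H)-one | O=C1C=C(Br)CO1 | starting material
14 | C12 B-alkyl-9-borabicyclo[3.3.1]nonane of 12 | CC1(C)C[C@H](O)C[C@]2(C)C(CCB3C4CCCC3CCC4)=C(CO)C[C@H](O)[C@H]12 | intermediate
15 | CNP0293367.1, (2S,5R,6S,10S) | CC1(C)C[C@H](O)C[C@]2(C)C(CCC3=CC(=O)OC3)=C(CO)C[C@H](O)[C@H]12 | target

Total step count: 9. Longest linear sequence: 9 steps (1 → 15); 4 and 13 are purchased and enter at steps 2 and 9.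

Steps most likely to fail

Step 2. The doubly methylated diene terminus may keep the diene out of the s-cis conformer, so that conversion is low or open-chain conjugate-addition products appear. Silyl transfer from the diene to the triflimide may also start an achiral background reaction and erode the enantiomeric purity. Fallback: setting out from 3 and 4, the annulation is run under a strong achiral promoter (AlBr3/AlMe3 10:1, toluene/CH2Cl2, −20 °C), the kind of mixed Lewis acid used for doubly hindered silyloxydiene–enone pairs. This should give the racemic cis-adduct, that is 5 together with the enantiomeric adduct F1. The two are separated by preparative chromatography on a chiral stationary phase, and the route is rejoined at 5.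

Step 5. Adventitious perrhenic acid may strip the silyl enol ethers, or the tertiary propargylic perrhenate may ionise towards Meyer–Schuster or elimination products instead of undergoing the allylic shift. Fallback: setting out from 7, an Appel-type halogenation with allylic rearrangement (CBr4, PPh3, CH2Cl2, −20 °C) should give the rearranged primary allylic bromide F2. Displacement with CsOAc in DMF gives the allylic acetate F3, and reductive ester cleavage (i-Bu2AlH, CH2Cl2, −78 °C) gives 8. Compound 8 is submitted directly to the step 6 conditions, so the route is rejoined at 8 and continues to 10.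

Step 7. Facial selectivity at C2 may be poor if the second ring conformer (C6 axial on ring A, C20 and the 4β-methyl diaxial) reacts competitively, since equatorial attack on that conformer gives the 2β-epimer. Fallback: setting out from 9, the two carbonyls are unmasked and reduced one after the other so that the C6 carbinol locks the ring conformation before C2 is touched.
- Buffered fluoride in limited amount (Bu4NF 2 equiv, AcOH, THF, −78 °C) should cleave the TMS ether and the more labile ring-B dienol silyl ether, whose extended enolate is the better leaving group. This gives the C6 ketone F4 with the C2 enol ether intact.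
- NaBH4 in MeOH/THF at −40 °C gives the 6α-carbinol F5. Its hydroxyl cannot be accommodated under ring A, so only the conformer with C9 axial remains.
- A second desilylation (Bu4NF, AcOH, THF, 0 °C) gives the C2 ketone F6.
- Reduction with NaBH4 or LiBH(s-Bu)3 at −78 °C from the only open β-face rejoins the route at 11.

Further compounds
F1 | step 2 | (4aS,8aR) enantiomer of adduct 5 | CC1(C)C=C(O[Si](C)(C)C(C)(C)C)C[C@@]2(C)C(=O)C(C)=CC(=O)[C@@H]12
F2 | step 5 | 17-bromo-9-ethynyl-Δ8 compound with C2 and C6 TBS enol ethers | CC1(C)C=C(O[Si](C)(C)C(C)(C)C)C[C@]2(C)C(C#C)=C(CBr)C=C(O[Si](C)(C)C(C)(C)C)[C@H]12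
F3 | step 5 | 17-acetoxy-9-ethynyl-Δ8 compound with C2 and C6 TBS enol ethers | CC1(C)C=C(O[Si](C)(C)C(C)(C)C)C[C@]2(C)C(C#C)=C(COC(C)=O)C=C(O[Si](C)(C)C(C)(C)C)[C@H]12
F4 | step 7 | 9-ethynyl-17-hydroxy-Δ8-6-ketone with C2 TBS enol ether | CC1(C)C=C(O[Si](C)(C)C(C)(C)C)C[C@]2(C)C(C#C)=C(CO)CC(=O)[C@H]12
F5 | step 7 | (6S) 6α,17-diol with C2 TBS enol ether | CC1(C)C=C(O[Si](C)(C)C(C)(C)C)C[C@]2(C)C(C#C)=C(CO)C[C@H](O)[C@H]12
F6 | step 7 | (5R,6S,10S)-9-ethynyl-6,17-dihydroxy-Δ8-2-ketone | CC1(C)CC(=O)C[C@]2(C)C(C#C)=C(CO)C[C@H](O)[C@H]12
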